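**Plan**

1. Retrosynthesis: once the acetonide and the silyl ether are removed, the C7–O and C8–H bonds and, on the ring B side chain, the C9'–O and C8'–H bonds are cut in one retro-hydration, leaving a Z C7=C8 aryl enol ether with an allyl group on ring B.
2. The C7=C8 bond is then cut (dehydration, then aldol C7–C8) into a ring A aldehyde and a ring B aryloxyacetate; the two alkyl aryl ether bonds lead back to vanillin, 2,2-dimethyl-1,3-dioxan-5-ol, 4-allyl-2,6-dimethoxyphenol and ethyl bromoacetate.
3. Enabling feature: C7 bears OH and H and C8 bears H and the oxygen of ring B, which is what a syn H/OH addition to a C7=C8 enol ether gives, and the 3-hydroxypropyl chain of ring B (C7'–C9') is an allyl group after anti-Markovnikov hydration.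
4. Forward order: no ring is formed; the chain is joined by the aldol addition, dehydrated to the Z enoate, reduced and silylated, then both alkenes are hydroborated and oxidized in one operation, and the protecting groups are removed.
5. Stereochemistry: the erythro relation follows from the Z geometry plus syn addition; the absolute (7S,8R) sense is imposed by the isopinocampheyl group of IpcBH2.

Key step: step 7

Remark on locants: C7, C8 and C9 are the benzylic carbon, the ether-bearing carbon and the CH2O carbon of the chain on ring A (the 3-methoxy-4-alkoxyphenyl ring); ring B is the 2,6-dimethoxyphenoxy ring and C7'–C9' its three-carbon chain.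

Remark on the reagent: IpcBH2 is used as a THF solution, liberated beforehand from its crystalline TMEDA adduct with BF3·OEt2 and filtered, so that no BF3 enters the reaction flask.

Assumption: the face preference of IpcBH2 made from (+)-α-pinene is carried over from its known behaviour with trisubstituted aryl alkenes, which predicts 7S. Should this enol ether respond in the opposite sense, the reagent from (−)-α-pinene is used with no other change.

**Route**

Step 1
Reactants: 1 vanillin; 2 2,2-dimethyl-1,3-dioxan-5-ol
Product: 3 4-[(2,2-dimethyl-1,3-dioxan-5-yl)oxy]-3-methoxybenzaldehyde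
Conditions: PPh3, DIAD, THF, 0 °C to rt
Reagents that add atoms: none
Why: Mitsunobu etherification, in which the acidic phenol of vanillin displaces the phosphonium-activated secondary hydroxyl of the symmetrical dioxanol while the aldehyde stays untouched; C5 of the dioxane carries two identical arms, so no stereocentre arises.

Step 2
Reactants: 4 4-allyl-2,6-dimethoxyphenol; 5 ethyl bromoacetate
Product: 6 ethyl (4-allyl-2,6-dimethoxyphenoxy)acetate
Conditions: K2CO3, acetone, reflux
Reagents that add atoms: none
Why: Williamson ether synthesis, the phenoxide formed with K2CO3 displacing bromide from the activated α-bromo ester by SN2 under conditions too mild to isomerize the allyl group.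

Step 3
Reactants: 6 ethyl (4-allyl-2,6-dimethoxyphenoxy)acetate; 3 4-[(2,2-dimethyl-1,3-dioxan-5-yl)oxy]-3-methoxybenzaldehyde
Product: 8 ethyl 3-hydroxy-3-(ring A aryl)-2-(ring B aryloxy)propanoate as a diastereomer mixture, via lithium enolate 7 (not isolated)
Conditions: LiN(i-Pr)2 (LDA), THF, −78 °C; then 3, −78 °C; AcOH quench
Reagents that add atoms: none
Why: Aldol addition of a lithium ester enolate to a non-enolizable aromatic aldehyde, forming the C7–C8 bond; the two new centres arise as a mixture, which is harmless because both are erased in step 4.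

Step 4
Reactants: 8 aldol adduct (diastereomer mixture)
Product: 10 ethyl (Z)-3-(ring A aryl)-2-(ring B aryloxy)prop-2-enoate, via benzylic mesylate 9 (not isolated)
Conditions: MsCl, Et3N, CH2Cl2, 0 °C; then DBU, 0 °C to rt; chromatography to remove any E isomer
Reagents that add atoms: none
Why: Mesylation followed by E1cB elimination through the ester enolate, which should converge both aldol diastereomers on the more stable Z alkene, with ring A trans to the ester group and cis to the ring B oxygen.

Step 5
Reactants: 10 ethyl (Z)-2-aryloxycinnamate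
Product: 11 (Z)-3-(ring A aryl)-2-(ring B aryloxy)prop-2-en-1-ol
Conditions: i-Bu2AlH (DIBAL-H), CH2Cl2, −78 °C; aq. potassium sodium tartrate work-up
Reagents that add atoms: none
Why: 1,2-Reduction of an α,β-unsaturated ester to the allylic alcohol by DIBAL-H, which leaves the enol ether, the allyl group and the acetonide alone and keeps the Z geometry.

Step 6
Reactants: 11 (Z)-allylic alcohol
Product: 12 (Z)-2-aryloxycinnamyl tert-butyldimethylsilyl ether carrying the ring B allyl group and the ring A acetonide
Conditions: TBSCl, imidazole, CH2Cl2, rt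
Reagents that add atoms: tert-butyldimethylsilyl chloride, CC(C)(C)[Si](C)(C)Cl
Why: Standard imidazole-promoted silylation of a primary alcohol, capping the hydroxyl so that it neither consumes B–H nor binds the borane in the next step.

Step 7
Reactants: 12 (Z)-2-aryloxycinnamyl silyl ether
Product: 14 (7S,8R) erythro 7,9'-diol with C9 silyl ether and acetonide, via bis(isopinocampheylboryl) adduct 13 (not isolated)
Conditions: IpcBH2 [from (+)-α-pinene, 3 equiv], THF, −25 to 0 °C; then NaBO3·4H2O, THF/H2O, rt
Reagents that add atoms: sodium perborate tetrahydrate (NaBO3·4H2O), [Na+].[Na+].O[B-]1(O)OO[B-](O)(O)OO1.O.O.O.O.O.O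
Why: Each B–H bond adds through a concerted four-centre transition state, boron to C7 and hydrogen to C8 on one face of the C7=C8 enol ether and boron to the terminal carbon C9' of the allyl group, and perborate then exchanges both C–B bonds for C–O bonds with retention. The closest known reaction type is the asymmetric hydroboration–oxidation of trisubstituted and aryl-substituted alkenes with IpcBH2, together with the hydroboration–oxidation of Z 2-aryloxycinnamyl derivatives to erythro arylglycerol aryl ethers. No ring is closed. The relative configuration of C7 and C8 is controlled by the Z geometry: ring A and C9 are trans, so syn delivery of OH to C7 and H to C8 leaves the C7 hydroxyl and the C8 aryloxy group anti, which is the erythro relation. The absolute configuration is controlled by the isopinocampheyl group, and the reagent from (+)-α-pinene is expected, by analogy with 1-arylcycloalkenes, to attack the face that gives 7S and therefore 8R. The step needs boron at C7, which the C8 oxygen (its lone pair makes C7 the nucleophilic carbon) and the full substitution of C8 secure, and it needs the β-aryloxy borane to survive, for which the addition is kept cold and free of BF3 and is oxidized at once under weakly basic conditions.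

Step 8
Reactants: 14 (7S,8R) erythro 7,9'-diol with C9 silyl ether and acetonide
Product: 15 (1S,2R)-1-{4-[(1,3-dihydroxypropan-2-yl)oxy]-3-methoxyphenyl}-2-[4-(3-hydroxypropyl)-2,6-dimethoxyphenoxy]propane-1,3-diol (target)
Conditions: AcOH/THF/H2O (3:1:1), rt to 40 °C
Reagents that add atoms: none
Why: Acid-catalysed hydrolysis should cleave the isopropylidene acetal and the primary silyl ether in one operation, and acetic acid is weak enough that the C7 benzylic alcohol should not ionize, so both stereocentres stay as set.

**Compound list**

1 | vanillin (4-hydroxy-3-methoxybenzaldehyde) | COc1cc(C=O)ccc1O | starting material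
2 | 2,2-dimethyl-1,3-dioxan-5-ol | OC1COC(C)(C)OC1 | starting material
3 | 4-[(2,2-dimethyl-1,3-dioxan-5-yl)oxy]-3-methoxybenzaldehyde | COc1cc(C=O)ccc1OC1COC(C)(C)OC1 | intermediate
4 | 4-allyl-2,6-dimethoxyphenol | C=CCc1cc(OC)c(O)c(OC)c1 | starting material
5 | ethyl bromoacetate | CCOC(=O)CBr | starting material
6 | ethyl [2,6-dimethoxy-4-(prop-2-en-1-yl)phenoxy]acetate | CCOC(=O)COc1c(OC)cc(CC=C)cc1OC | intermediate
7 | lithium enolate of 6 | [Li+].CCOC([O-])=COc1c(OC)cc(CC=C)cc1OC | intermediate (not isolated)
8 | ethyl 3-{4-[(2,2-dimethyl-1,3-dioxan-5-yl)oxy]-3-methoxyphenyl}-2-[2,6-dimethoxy-4-(prop-2-en-1-yl)phenoxy]-3-hydroxypropanoate, racemic mixture of diastereomers (stereocentres undefined) | COc1cc(C(O)C(C(=O)OCC)Oc2c(OC)cc(CC=C)cc2OC)ccc1OC1COC(C)(C)OC1 | intermediate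
9 | 3-methanesulfonate of 8 (stereocentres undefined) | COc1cc(C(OS(C)(=O)=O)C(C(=O)OCC)Oc2c(OC)cc(CC=C)cc2OC)ccc1OC1COC(C)(C)OC1 | intermediate (not isolated)
10 | ethyl (2Z)-3-{4-[(2,2-dimethyl-1,3-dioxan-5-yl)oxy]-3-methoxyphenyl}-2-[2,6-dimethoxy-4-(prop-2-en-1-yl)phenoxy]prop-2-enoate | COc1cc(/C=C(/C(=O)OCC)Oc2c(OC)cc(CC=C)cc2OC)ccc1OC1COC(C)(C)OC1 | intermediate
11 | (2Z)-3-{4-[(2,2-dimethyl-1,3-dioxan-5-yl)oxy]-3-methoxyphenyl}-2-[2,6-dimethoxy-4-(prop-2-en-1-yl)phenoxy]prop-2-en-1-ol | COc1cc(/C=C(/CO)Oc2c(OC)cc(CC=C)cc2OC)ccc1OC1COC(C)(C)OC1 | intermediate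
12 | tert-butyl({(2Z)-3-{4-[(2,2-dimethyl-1,3-dioxan-5-yl)oxy]-3-methoxyphenyl}-2-[2,6-dimethoxy-4-(prop-2-en-1-yl)phenoxy]prop-2-en-1-yl}oxy)dimethylsilane | COc1cc(/C=C(/CO[Si](C)(C)C(C)(C)C)Oc2c(OC)cc(CC=C)cc2OC)ccc1OC1COC(C)(C)OC1 | intermediate
13 | adduct of 12 with two IpcBH2 units: Ipc(H)B on C7 (syn to the new C8–H, same spatial arrangement as in 14) and Ipc(H)B on C9', isopinocampheyl groups from (+)-α-pinene | COc1cc([C@H](B[C@@H]2C[C@@H]3C[C@H]([C@H]2C)C3(C)C)[C@@H](CO[Si](C)(C)C(C)(C)C)Oc2c(OC)cc(CCCB[C@@H]3C[C@@H]4C[C@H]([C@H]3C)C4(C)C)cc2OC)ccc1OC1COC(C)(C)OC1 | intermediate (not isolated)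
14 | (1S,2R)-3-{[tert-butyl(dimethyl)silyl]oxy}-1-{4-[(2,2-dimethyl-1,3-dioxan-5-yl)oxy]-3-methoxyphenyl}-2-[4-(3-hydroxypropyl)-2,6-dimethoxyphenoxy]propan-1-ol (7S,8R, erythro) | COc1cc([C@H](O)[C@@H](CO[Si](C)(C)C(C)(C)C)Oc2c(OC)cc(CCCO)cc2OC)ccc1OC1COC(C)(C)OC1 | intermediate
15 | (1S,2R)-1-{4-[(1,3-dihydroxypropan-2-yl)oxy]-3-methoxyphenyl}-2-[4-(3-hydroxypropyl)-2,6-dimethoxyphenoxy]propane-1,3-diol (7S,8R, erythro) | COc1cc([C@H](O)[C@@H](CO)Oc2c(OC)cc(CCCO)cc2OC)ccc1OC(CO)CO | target

**Step count and risks**

Total: 8 steps. Longest linear sequence: 7 steps (steps 2 to 8 from 4-allyl-2,6-dimethoxyphenol, or steps 1 and 3 to 8 from vanillin).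

Steps most likely to fail:

Step 7. The isopinocampheyl group may discriminate poorly between the two faces of this heavily oxygenated enol ether, which would erode enantiomeric purity. The C7 borane may also undergo β-elimination with loss of the ring B phenoxide before it is oxidized. The fallback gives up reagent control and sets out from 12. Hydroboration with BH3·SMe2 (THF, 0 °C) and oxidation with NaBO3·4H2O is established for this substrate class; syn addition to the Z alkene still fixes the erythro relation and should give the racemic erythro 7,9'-diol F1. Its enantiomers are then separated by preparative HPLC on a cellulose tris(3,5-dimethylphenylcarbamate) phase, and the (7S,8R) enantiomer re-enters the route as 14.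

Step 4. Geometric control in the elimination may be incomplete, or the aldol may fragment by retro-aldol under DBU; any E alkene carried forward would end as the threo series. The fallback builds the double bond in one olefination and sets out from 6. Deprotonation with LiN(i-Pr)2 (THF, −78 °C) and trapping with ClP(OEt)2 should give ethyl 2-(diethoxyphosphanyl)-2-(4-allyl-2,6-dimethoxyphenoxy)acetate F2, which is oxidized in the same flask with aqueous H2O2 to ethyl 2-(diethoxyphosphoryl)-2-(4-allyl-2,6-dimethoxyphenoxy)acetate F3. Horner–Wadsworth–Emmons olefination of aldehyde 3 with F3 (NaH, THF, 0 °C to rt) is expected to favor the isomer with ring A trans to the ester, and the path comes back to the route at 10.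

Step 1. Substitution at the secondary carbinol carbon of 2, flanked by two oxygen-bearing methylene groups, may be slow, so that alkylation of the reduced azodicarboxylate takes over. The fallback reverses the polarity and sets out from 2. Its sodium alkoxide (NaH, DMF, rt to 60 °C) displaces fluoride from commercial 4-fluoro-3-methoxybenzaldehyde (COc1cc(C=O)ccc1F) in an SNAr reaction activated by the para formyl group, and the path comes back to the route at 3. No compound outside the list is made on this path (F0).

**Further compounds**

F1 | step 7 | racemic erythro 7,9'-diol (1:1 mixture of 14 and its enantiomer) | COc1cc([C@H](O)[C@@H](CO[Si](C)(C)C(C)(C)C)Oc2c(OC)cc(CCCO)cc2OC)ccc1OC1COC(C)(C)OC1.COc1cc([C@@H](O)[C@H](CO[Si](C)(C)C(C)(C)C)Oc2c(OC)cc(CCCO)cc2OC)ccc1OC1COC(C)(C)OC1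
F2 | step 4 | ethyl 2-(diethoxyphosphanyl)-2-(4-allyl-2,6-dimethoxyphenoxy)acetate | CCOC(=O)C(Oc1c(OC)cc(CC=C)cc1OC)P(OCC)OCC
F3 | step 4 | ethyl 2-(diethoxyphosphoryl)-2-(4-allyl-2,6-dimethoxyphenoxy)acetate | CCOC(=O)C(Oc1c(OC)cc(CC=C)cc1OC)P(=O)(OCC)OCC
F0 | step 1 | none | none
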